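Ring letters: A = phenol ring (OH, O-aryl ortho to it, CH2 para to it), B = 1,3-phenylene, C = catechol ring (CH2, two OH, O-aryl), D = 1,4-phenylene.
A direct plan would make both diaryl ethers by copper-catalysed O-arylation of catechol, giving the salicylaldehyde A1 (3-(4-bromophenoxy)-2-hydroxy-5-iodobenzaldehyde) and the styrene A2 (2-(3-ethenylphenoxy)phenol). It would join them by a Bu3SnH-mediated aryl-radical addition to the styrene, iodinate and vinylate ring A to the bromo styrene A3, close the 19-membered ring by a second aryl-radical addition to the macrocyclic salicylaldehyde A4, and end with a Dakin oxidation.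
Weak step 1, the intermolecular radical hydroarylation that joins the halves: reduction of the aryl radical by Bu3SnH and by the phenol and aldehyde hydrogens would compete with addition, so an excess of the styrene half would be consumed and telomers would form.
Weak step 2, the radical macrocyclisation of A3: an aryl radical is too short-lived to find a distal alkene at 1 mM, the ring closure has no precedent, and it would sit one step from the end.
Weak step 3, the late corrections of the oxygen pattern: ring A would be iodinated on an advanced intermediate with two competing para sites, and one ring C hydroxyl would only be revealed by Dakin oxidation of the electron-rich macrocycle.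

**Retrosynthetic overview**
Key disconnection: both CH2–CH2 bonds of the two Ar–CH2–CH2–Ar bridges (ring A to ring D, ring B to ring C) are cut at once. Each bridge is traced back to a benzyl arylacetate unit Ar–CH2–O–C(=O)–CH2–Ar′ that loses CO2 on irradiation.
The 19-membered carbocycle therefore arises by double ring contraction (23 → 21 → 19) of a macrodiolide. The oxygen-rich rings A and C carry the benzylic alcohol ends and rings B and D the arylacetic acid ends.
Ring order: two diaryl ethers (Ullmann) → head-to-tail ester, which fixes which rings are joined → 23-membered lactone ring → 19-membered ring in the key step.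
All six oxygens come with commercial building blocks, so no late aromatic oxidation or halogenation is needed. The ring is closed by esterification, not by a tin hydride radical chain.

Key step: step 7

Remark: the target has no stereocentre; the three phenols are carried as methyl ethers.

**Step 1**
Reactants: 1 5-(hydroxymethyl)-2-methoxyphenol (isovanillyl alcohol); 2 2-(3-bromophenyl)acetic acid
Product: 3 2-[3-[5-(hydroxymethyl)-2-methoxyphenoxy]phenyl]acetic acid
Conditions: 1 (1.2 equiv), CuI (10 mol%), picolinic acid (20 mol%), K3PO4 (4 equiv), DMSO, 90 °C, Ar; then aq. HCl to pH 3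
Reagents that add atoms: none
Why: Ullmann-type copper-catalysed O-arylation of the phenoxide of 1 with an unhindered aryl bromide; the benzylic alcohol and the carboxylate are spectators, and the meta relation of OH and CH2OH in 1 rules out quinone methide formation.

**Step 2**
Reactants: 3 2-[3-[5-(hydroxymethyl)-2-methoxyphenoxy]phenyl]acetic acid
Product: 4 prop-2-enyl 2-[3-[5-(hydroxymethyl)-2-methoxyphenoxy]phenyl]acetate
Conditions: allyl bromide (1.2 equiv), KHCO3 (1.5 equiv), DMF, rt
Reagents that add atoms: allyl bromide, C=CCBr
Why: Carboxylate O-alkylation (SN2) with a weak base leaves the benzylic alcohol free and masks the ring B acid as an ester that zerovalent palladium can later remove without touching benzylic esters.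

**Step 3**
Reactants: 5 3-bromo-4,5-dimethoxybenzaldehyde; 6 2-(4-hydroxyphenyl)acetic acid
Product: 7 2-[4-(5-formyl-2,3-dimethoxyphenoxy)phenyl]acetic acid
Conditions: 6 (1.3 equiv), CuI (10 mol%), picolinic acid (20 mol%), K3PO4 (4 equiv), DMSO, 100 °C, Ar; then aq. HCl to pH 3
Reagents that add atoms: none
Why: Ullmann-type copper-catalysed O-arylation of the phenoxide of 6 with the ortho-methoxy aryl bromide; the non-enolisable aldehyde is carried as the latent benzylic alcohol of ring C, and exclusion of air prevents oxidative decarboxylation of the arylacetate.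

**Step 4**
Reactants: 4 prop-2-enyl 2-[3-[5-(hydroxymethyl)-2-methoxyphenoxy]phenyl]acetate; 7 2-[4-(5-formyl-2,3-dimethoxyphenoxy)phenyl]acetic acid
Product: 8 [4-methoxy-3-[3-(2-oxo-2-prop-2-enoxyethyl)phenoxy]phenyl]methyl 2-[4-(5-formyl-2,3-dimethoxyphenoxy)phenyl]acetate
Conditions: EDC·HCl (1.3 equiv), DMAP (0.2 equiv), CH2Cl2, 0 °C to rt
Reagents that add atoms: none
Why: Steglich esterification joins the only free alcohol (ring A benzylic OH of 4) with the only free acid (ring D arylacetic acid of 7), which fixes the head-to-tail order of the four rings.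

**Step 5**
Reactants: 8 [4-methoxy-3-[3-(2-oxo-2-prop-2-enoxyethyl)phenoxy]phenyl]methyl 2-[4-(5-formyl-2,3-dimethoxyphenoxy)phenyl]acetate
Product: 10 2-[3-[5-[[2-[4-[5-(hydroxymethyl)-2,3-dimethoxyphenoxy]phenyl]acetyl]oxymethyl]-2-methoxyphenoxy]phenyl]acetic acid (seco hydroxy acid), via hydroxy allyl ester 9 (not isolated)
Conditions: NaBH4 (0.6 equiv), THF/MeOH 10:1, 0 °C; then morpholine (5 equiv), Pd(PPh3)4 (5 mol%), rt; aq. KHSO4 work-up
Reagents that add atoms: none
Why: Borohydride reduces the aromatic aldehyde but not the esters at 0 °C, and the allyl ester is then cleaved through a π-allyl palladium complex trapped by morpholine (Tsuji–Trost deallylation), conditions under which the two benzylic esters should be inert.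

**Step 6**
Reactants: 10 seco hydroxy acid
Product: 11 23-membered macrodiolide (ring A–CH2–O–C(=O)–CH2–ring D and ring B–CH2–C(=O)–O–CH2–ring C lactone bridges; diaryl ethers A–O–B and C–O–D; one OMe on ring A, two on ring C)
Conditions: 2-methyl-6-nitrobenzoic anhydride (1.5 equiv), DMAP (6 equiv), CH2Cl2, rt, 10 added over 12 h to a final 2 mM
Reagents that add atoms: none
Why: Shiina macrolactonisation: the mixed anhydride of the arylacetic acid acylates the ring C benzylic alcohol under DMAP catalysis, and slow addition at high dilution favours the unstrained 23-membered ring over oligomers.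

**Step 7**
Reactants: 11 23-membered macrodiolide
Product: 13 marchantin A tri-O-methyl ether (the target with OMe in place of its three OH), via 21-membered monolactone 12 (not isolated)
Conditions: hν (254 nm, low-pressure Hg lamp, quartz), degassed MeCN, 1 mM, 20 °C, until 11 and 12 are consumed
Reagents that add atoms: none
Why: Excitation of the alkoxy-substituted benzyl ester chromophores cleaves each benzylic C–O bond to a benzyl radical and an arylacetoxyl radical, which loses CO2 within nanoseconds; the two benzyl radicals, still tethered through the rest of the macrocycle, recombine to the CH2–CH2 bond. The closest known reaction type is the photodecarboxylation of benzyl arylacetates to 1,2-diarylethanes, including the photoextrusion of CO2 from cyclic bis(benzyl ester) diesters to cyclophanes. Both rings close by recombination of a tethered benzyl/benzyl biradical, first to a 21-membered lactone ring (23 → 21), then to the 19-membered carbocycle (21 → 19); the order of the two extrusions does not matter. No stereocentre is formed. The step needs C–C recombination at the two benzylic carbons in preference to trapping of benzyl cations, coupling at ring carbons or intermolecular coupling. The non-nucleophilic solvent returns ion pairs to ester, the fast decarboxylation feeds the radical channel, the para positions of the ring A, ring C and ring D benzyl radicals are blocked by oxygen substituents, and the tether at 1 mM disfavours dimers.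

**Step 8**
Reactants: 13 marchantin A tri-O-methyl ether
Product: 14 marchantin A (CNP0495401.0)
Conditions: BBr3 (9 equiv), CH2Cl2, −78 °C to rt; then MeOH, H2O
Reagents that add atoms: none
Why: Lewis acid demethylation of the three aryl methyl ethers by BBr3 (via aryloxyboranes and bromomethane) leaves the diaryl ethers and the bridges intact; the product has no stereocentre.

**Compound list**
1 | 5-(hydroxymethyl)-2-methoxyphenol (isovanillyl alcohol) | COc1ccc(CO)cc1O | starting material
2 | 2-(3-bromophenyl)acetic acid | OC(=O)Cc1cccc(Br)c1 | starting material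
3 | 2-[3-[5-(hydroxymethyl)-2-methoxyphenoxy]phenyl]acetic acid | COc1ccc(CO)cc1Oc1cccc(CC(=O)O)c1 | intermediate
4 | prop-2-enyl 2-[3-[5-(hydroxymethyl)-2-methoxyphenoxy]phenyl]acetate | COc1ccc(CO)cc1Oc1cccc(CC(=O)OCC=C)c1 | intermediate
5 | 3-bromo-4,5-dimethoxybenzaldehyde | COc1cc(C=O)cc(Br)c1OC | starting material
6 | 2-(4-hydroxyphenyl)acetic acid | OC(=O)Cc1ccc(O)cc1 | starting material
7 | 2-[4-(5-formyl-2,3-dimethoxyphenoxy)phenyl]acetic acid | COc1cc(C=O)cc(Oc2ccc(CC(=O)O)cc2)c1OC | intermediate
8 | [4-methoxy-3-[3-(2-oxo-2-prop-2-enoxyethyl)phenoxy]phenyl]methyl 2-[4-(5-formyl-2,3-dimethoxyphenoxy)phenyl]acetate | COc1ccc(COC(=O)Cc2ccc(Oc3cc(C=O)cc(OC)c3OC)cc2)cc1Oc1cccc(CC(=O)OCC=C)c1 | intermediate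
9 | [4-methoxy-3-[3-(2-oxo-2-prop-2-enoxyethyl)phenoxy]phenyl]methyl 2-[4-[5-(hydroxymethyl)-2,3-dimethoxyphenoxy]phenyl]acetate (hydroxy allyl ester, not isolated) | COc1ccc(COC(=O)Cc2ccc(Oc3cc(CO)cc(OC)c3OC)cc2)cc1Oc1cccc(CC(=O)OCC=C)c1 | intermediate
10 | 2-[3-[5-[[2-[4-[5-(hydroxymethyl)-2,3-dimethoxyphenoxy]phenyl]acetyl]oxymethyl]-2-methoxyphenoxy]phenyl]acetic acid (seco hydroxy acid) | COc1ccc(COC(=O)Cc2ccc(Oc3cc(CO)cc(OC)c3OC)cc2)cc1Oc1cccc(CC(=O)O)c1 | intermediate
11 | 23-membered macrodiolide (two benzyl arylacetate bridges, two diaryl ethers, three OMe) | COc1ccc2cc1Oc1cccc(c1)CC(=O)OCc1cc(OC)c(OC)c(c1)Oc1ccc(cc1)CC(=O)OC2 | intermediate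
12 | 21-membered monolactone (ring B–CH2CH2–ring C bridge formed, ring A/ring D lactone bridge intact; not isolated) | COc1ccc2cc1Oc1cccc(c1)CCc1cc(OC)c(OC)c(c1)Oc1ccc(cc1)CC(=O)OC2 | intermediate
13 | marchantin A tri-O-methyl ether | COc1ccc2cc1Oc1cccc(c1)CCc1cc(OC)c(OC)c(c1)Oc1ccc(cc1)CC2 | intermediate
14 | marchantin A (CNP0495401.0) | Oc1ccc2cc1Oc1cccc(c1)CCc1cc(O)c(O)c(c1)Oc1ccc(cc1)CC2 | target

**Count and risks**
Total steps: 8. Longest linear sequence: 7 (steps 1, 2, 4, 5, 6, 7, 8).

Steps most likely to fail:

1. Step 7. The light-induced C–O cleavage may go mainly through ion pairs that return to ester, the benzyl radicals may recombine at ring carbons, and the diaryl ether product may photolyse during the long irradiation that two extrusions need.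
Fallback (sets out from 3 and 7, comes back at 13): both bridges would be built without light by two Perkin condensations, each followed by thermal loss of CO2 from the acrylic acid. 7 would be esterified (MeI, KHCO3, DMF) to methyl 2-[4-(5-formyl-2,3-dimethoxyphenoxy)phenyl]acetate F1. Perkin condensation of the arylacetic acid 3 with the aldehyde F1 (Ac2O, Et3N, 120 °C; the benzylic OH is acetylated on the way) should give the (E)-2,3-diarylacrylic acid F2. LiOH (THF/H2O) would free the ring D acid and the ring A alcohol to the diacid alcohol F3, and Dess–Martin periodinane would give the aldehyde diacid F4. A second, intramolecular Perkin condensation at 5 mM (Ac2O, Et3N, 110 °C) would close the ring to the macrocyclic bis(acrylic acid) F5. Cu powder in quinoline at 210 °C would remove both carboxyl groups to the macrocyclic bis-(Z)-stilbene F6, and H2 over Pd on carbon would give 13.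

2. Step 6. Intermolecular acylation may give linear and cyclic oligomers, and the activated arylacetic acid may form a ketene that is consumed unproductively.
Fallback (sets out from 10, comes back at 11): the alcohol would be activated in place of the acid by a Mitsunobu macrolactonisation (PPh3, diisopropyl azodicarboxylate, toluene/THF, slow addition to 2 mM). The carboxylate then displaces the activated ring C benzylic oxygen, so no activated acyl species is present; no new compound is isolated.

3. Step 3. Oxidative addition into the ortho-methoxy aryl bromide may be slow, so that protodebromination and sequestering of copper by the carboxylate take over.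
Fallback (does not branch from a numbered compound: 5 and 6 are replaced by two commercial materials; comes back at 7): the roles of the rings would be reversed in a room-temperature oxidative Chan–Lam–Evans coupling. The phenol 3-hydroxy-4,5-dimethoxybenzaldehyde F7 and [4-(2-ethoxy-2-oxoethyl)phenyl]boronic acid F8 (Cu(OAc)2, pyridine, 4 Å molecular sieves, CH2Cl2, air) should give ethyl 2-[4-(5-formyl-2,3-dimethoxyphenoxy)phenyl]acetate F9, and LiOH (THF/H2O, 0 °C) would give 7.

**Further compounds**
F1 | step 7 | methyl 2-[4-(5-formyl-2,3-dimethoxyphenoxy)phenyl]acetate | COc1cc(C=O)cc(Oc2ccc(CC(=O)OC)cc2)c1OC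
F2 | step 7 | (E)-2-[3-[5-(acetyloxymethyl)-2-methoxyphenoxy]phenyl]-3-[3,4-dimethoxy-5-[4-(2-methoxy-2-oxoethyl)phenoxy]phenyl]prop-2-enoic acid | COc1ccc(COC(C)=O)cc1Oc1cccc(c1)/C(C(=O)O)=C\c1cc(OC)c(OC)c(c1)Oc1ccc(CC(=O)OC)cc1
F3 | step 7 | (E)-3-[3-[4-(carboxymethyl)phenoxy]-4,5-dimethoxyphenyl]-2-[3-[5-(hydroxymethyl)-2-methoxyphenoxy]phenyl]prop-2-enoic acid | COc1ccc(CO)cc1Oc1cccc(c1)/C(C(=O)O)=C\c1cc(OC)c(OC)c(c1)Oc1ccc(CC(=O)O)cc1
F4 | step 7 | (E)-3-[3-[4-(carboxymethyl)phenoxy]-4,5-dimethoxyphenyl]-2-[3-(5-formyl-2-methoxyphenoxy)phenyl]prop-2-enoic acid | COc1ccc(C=O)cc1Oc1cccc(c1)/C(C(=O)O)=C\c1cc(OC)c(OC)c(c1)Oc1ccc(cc1)CC(=O)O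
F5 | step 7 | macrocyclic bis[(E)-2,3-diarylacrylic acid] (CO2H on the bridge carbons next to ring B and ring D) | COc1ccc2cc1Oc1cccc(c1)/C(C(=O)O)=C\c1cc(OC)c(OC)c(c1)Oc1ccc(cc1)/C(C(=O)O)=C\2
F6 | step 7 | macrocyclic bis-(Z)-stilbene (marchantin A tri-O-methyl ether with both bridges as cis CH=CH) | COc1ccc2cc1Oc1cccc(c1)/C=C\c1cc(OC)c(OC)c(c1)Oc1ccc(cc1)/C=C\2
F0 | step 6 | none | none
F7 | step 3 | 3-hydroxy-4,5-dimethoxybenzaldehyde | COc1cc(C=O)cc(O)c1OC
F8 | step 3 | [4-(2-ethoxy-2-oxoethyl)phenyl]boronic acid | CCOC(=O)Cc1ccc(B(O)O)cc1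
F9 | step 3 | ethyl 2-[4-(5-formyl-2,3-dimethoxyphenoxy)phenyl]acetate | CCOC(=O)Cc1ccc(Oc2cc(C=O)cc(OC)c2OC)cc1
A1 | direct plan | 3-(4-bromophenoxy)-2-hydroxy-5-iodobenzaldehyde | O=Cc1cc(I)cc(Oc2ccc(Br)cc2)c1O
A2 | direct plan | 2-(3-ethenylphenoxy)phenol | Oc1ccccc1Oc1cccc(C=C)c1
A3 | direct plan | 3-(4-bromophenoxy)-5-[2-[3-(5-ethenyl-2-hydroxyphenoxy)phenyl]ethyl]-2-hydroxybenzaldehyde | O=Cc1cc(CCc2cccc(Oc3cc(C=C)ccc3O)c2)cc(Oc2ccc(Br)cc2)c1O
A4 | direct plan | macrocyclic salicylaldehyde (marchantin A with CHO in place of the ring C hydroxyl meta to the bridge) | Oc1ccc2cc1Oc1cccc(c1)CCc1cc(C=O)c(O)c(c1)Oc1ccc(cc1)CC2
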